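**Retrosynthetic overview**
- Ring A (C4a, C5, C6, C7, C8, C8a) has oxygen on C5, C6, C7 and C8a and hydrogen only on C8. Its C4a–C8a edge, shared with ring C, is the C5=C6 enone bond of a monocyclic 2,3-dihydro-4H-pyran-4-one.
- Key disconnection: C4a–C5 and C8–C8a. A 5-bromodihydropyranone that already carries C2, C3 and ring B takes up C5–C8 as 1,2,3-trimethoxy-1-(trimethylsilyloxy)butadiene. Loss of HBr and MeOH then gives the arene.
- Ring C: C2–C3 and O1–C6 come from an asymmetric hetero-Diels–Alder reaction of the ring B aldehyde (sets C2). C3–O is installed trans to the aryl group by Rubottom oxidation, followed by O-methylation and C5 bromination.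
- Ring B comes from 2-methoxyhydroquinone (benzylation, formylation). The diene comes from methyl methoxyacetate in three steps.
- Order of rings: B (bought), C (step 3), A (step 11). End game: 5-O-methylation, then hydrogenolysis.

Key step: step 11

Assumption: the sense of induction in step 3 is taken from the behaviour of BINOL/Ti(OiPr)4 with simple aromatic aldehydes, where (S)-BINOL gives the (S)-carbinol centre. Both BINOL antipodes are commercial, and the one that gives (S)-7 is meant.

**Step 1**
Reactants: 1 2-methoxyhydroquinone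
Product: 2 1,4-bis(benzyloxy)-2-methoxybenzene
Conditions: BnBr (2.3 equiv), K2CO3 (3 equiv), DMF, N2, rt to 50 °C
Reagents that add atoms: benzyl bromide, BrCc1ccccc1
Why: Williamson ether synthesis in which both phenoxides are alkylated by the benzylic bromide, with inert gas preventing air oxidation of the hydroquinone.

**Step 2**
Reactants: 2 1,4-bis(benzyloxy)-2-methoxybenzene
Product: 4 2,5-bis(benzyloxy)-4-methoxybenzaldehyde, via aryl iminium chloride 3 (not isolated)
Conditions: POCl3 (1.5 equiv), DMF, 0 to 70 °C; then H2O, 0 °C to rt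
Reagents that add atoms: N,N-dimethylformamide, CN(C)C=O (formyl CH); water, O (formyl oxygen)
Why: Vilsmeier–Haack formylation attacks the one unhindered position that is para to the methoxy group and ortho to a benzyloxy group, as is general for 1,2,4-trialkoxybenzenes, and hydrolysis of 3 frees the aldehyde.

**Step 3**
Reactants: 4 2,5-bis(benzyloxy)-4-methoxybenzaldehyde; 5 (E)-1-methoxy-3-(trimethylsilyloxy)buta-1,3-diene
Product: 7 (S)-2-[2,5-bis(benzyloxy)-4-methoxyphenyl]-2,3-dihydro-4H-pyran-4-one, via silylated aldol adduct 6 (not isolated)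
Conditions: Ti(OiPr)4 (10 mol %), (S)-BINOL (20 mol %), 4 Å MS, Et2O, −20 °C; then TFA (0.1 equiv), CH2Cl2, 0 °C, short contact, NaHCO3 quench
Reagents that add atoms: none
Why: Catalytic asymmetric hetero-Diels–Alder reaction in its stepwise form (enantioselective Mukaiyama aldol addition, then acid-induced 6-endo oxa-Michael closure with loss of methanol), in which the chiral BINOL–titanium Lewis acid shields one face of the bound aldehyde and so sets the benzylic centre (S here, R by descriptor once C3 bears oxygen).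

**Step 4**
Reactants: 7 (S)-2-[2,5-bis(benzyloxy)-4-methoxyphenyl]-2,3-dihydro-4H-pyran-4-one
Product: 9 (S)-2-[2,5-bis(benzyloxy)-4-methoxyphenyl]-4-(trimethylsilyloxy)-2H-pyran, via lithium dienolate 8 (not isolated)
Conditions: TMSCl (1.5 equiv, present from the start), LDA (1.15 equiv), THF, −78 °C; pentane, filtration, used crude
Reagents that add atoms: chlorotrimethylsilane, C[Si](C)(C)Cl
Why: Kinetic α'-deprotonation of a vinylogous ester whose only enolisable position is C3, run with in situ quench so that 8 is O-silylated before it can expel O1 by retro-oxa-Michael ring opening.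

**Step 5**
Reactants: 9 (S)-2-[2,5-bis(benzyloxy)-4-methoxyphenyl]-4-(trimethylsilyloxy)-2H-pyran
Product: 11 (2R,3R)-2-[2,5-bis(benzyloxy)-4-methoxyphenyl]-3-hydroxy-2,3-dihydro-4H-pyran-4-one, via 3-silyloxy ketone 10 (not isolated)
Conditions: dimethyldioxirane (1.05 equiv, acetone), CH2Cl2, −78 to −30 °C; then 10% aq citric acid, THF, 0 °C
Reagents that add atoms: dimethyldioxirane, CC1(C)OO1
Why: Rubottom oxidation in which the oxidant attacks the C3=C4 silyl enol ether, the most electron-rich π bond, on the face opposite the C2 aryl group, so that the new C3–O bond is trans to the aryl group (3R), which is also the thermodynamically preferred diequatorial arrangement.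

**Step 6**
Reactants: 11 (2R,3R)-2-[2,5-bis(benzyloxy)-4-methoxyphenyl]-3-hydroxy-2,3-dihydro-4H-pyran-4-one
Product: 12 (2R,3R)-2-[2,5-bis(benzyloxy)-4-methoxyphenyl]-3-methoxy-2,3-dihydro-4H-pyran-4-one
Conditions: MeI (10 equiv), Ag2O (2.5 equiv), 4 Å MS, CH2Cl2, rt, dark
Reagents that add atoms: iodomethane, CI
Why: Purdie methylation etherifies the secondary alcohol without a soluble base, so H3 next to the ketone is not removed and neither C3 epimerisation nor opening of the C2–O1 bond sets in.

**Step 7**
Reactants: 12 (2R,3R)-2-[2,5-bis(benzyloxy)-4-methoxyphenyl]-3-methoxy-2,3-dihydro-4H-pyran-4-one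
Product: 13 (2R,3R)-2-[2,5-bis(benzyloxy)-4-methoxyphenyl]-5-bromo-3-methoxy-2,3-dihydro-4H-pyran-4-one
Conditions: NBS (1.02 equiv), CH2Cl2, −20 to 0 °C, dark
Reagents that add atoms: N-bromosuccinimide, O=C1CCC(=O)N1Br
Why: Electrophilic α-halogenation of a vinylogous ester (bromonium transfer to the nucleophilic C5, then loss of H5), which in a non-polar solvent should outrun substitution on ring B, since the ring B positions activated by two alkoxy groups are either substituted (C1', C5') or flanked on both sides (C3').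

**Step 8**
Reactants: 14 methyl methoxyacetate
Product: 17 methyl 2-methoxy-3-oxobutanoate, via lithium ester enolate 15 (not isolated), via lithium hemiaminal alkoxide 16 (not isolated)
Conditions: LDA (1.05 equiv), THF, −78 °C; N-methoxy-N-methylacetamide (0.9 equiv), −78 °C; then 1 M HCl, −78 °C to rt
Reagents that add atoms: N-methoxy-N-methylacetamide, CC(=O)N(C)OC
Why: Crossed Claisen-type acylation of an ester enolate by an N-methoxy-N-methylamide, in which the chelated tetrahedral adduct 16 persists until the quench, so the acidic β-keto ester never meets unreacted enolate.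

**Step 9**
Reactants: 17 methyl 2-methoxy-3-oxobutanoate
Product: 19 methyl 2,3-dimethoxybut-2-enoate (E/Z mixture), via dimethyl ketal 18 (not isolated)
Conditions: HC(OMe)3 (3 equiv), H2SO4 (cat.), rt; then distillation from the acid
Reagents that add atoms: trimethyl orthoformate, COC(OC)OC
Why: Orthoformate ketalisation of the ketone followed by acid-catalysed loss of methanol, the standard route from β-keto esters to β-alkoxy enoates, where the double-bond geometry and position are irrelevant because every isomer gives the same dienolate in step 10.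

**Step 10**
Reactants: 19 methyl 2,3-dimethoxybut-2-enoate
Product: 21 1,2,3-trimethoxy-1-(trimethylsilyloxy)buta-1,3-diene, via lithium dienolate 20 (not isolated)
Conditions: LDA (1.1 equiv), THF, −78 °C; TMSCl (1.3 equiv), −78 °C to rt; pentane, filtration, bulb-to-bulb distillation
Reagents that add atoms: chlorotrimethylsilane, C[Si](C)(C)Cl
Why: γ-Deprotonation of a β-alkoxy enoate with no α hydrogen and O-silylation of the dienolate, the usual preparation of vinylketene silyl acetals, where the ketene acetal geometry is irrelevant because that carbon becomes sp2 C5.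

**Step 11**
Reactants: 13 (2R,3R)-2-[2,5-bis(benzyloxy)-4-methoxyphenyl]-5-bromo-3-methoxy-2,3-dihydro-4H-pyran-4-one; 21 1,2,3-trimethoxy-1-(trimethylsilyloxy)buta-1,3-diene
Product: 24 (2R,3R)-2-[2,5-bis(benzyloxy)-4-methoxyphenyl]-5-hydroxy-3,6,7-trimethoxychroman-4-one, via bromo ketal cycloadduct 22 (not isolated), via 5-O-silyl chromanone 23 (not isolated)
Conditions: 21 (4 equiv, two portions), 2,6-lutidine (1.5 equiv), toluene (1 M), 100 °C, sealed tube, Ar; then 10% aq citric acid, THF, rt
Reagents that add atoms: none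
Why: Proposed new method: the tetra-donor diene 21 is most nucleophilic at its unsubstituted methylene carbon, which bonds to C6 of 13 (the enone β carbon, future C8a), while the ketene acetal carbon bonds to the bromine-bearing C5 (future C4a) in a concerted but strongly asynchronous normal-demand [4+2] cycloaddition that gives adduct 22. The closest known reaction type is the regioselective cycloaddition of 1-alkoxy-1-silyloxybuta-1,3-dienes to 2-haloquinones and α-halo enones followed by spontaneous aromatisation; a β-alkoxy-α-bromo enone has not been shown as the 2π partner and is a weaker acceptor, which is why heat, high concentration and excess diene are specified. Ring A closes as a six-membered carbocycle by intermolecular [4+2] annulation onto the C4a–C8a edge of ring C (new bonds C8–C8a and C4a–C5), after which 22 loses methanol from the allylic C5 ketal (H from C8) and HBr (Br from C4a, H from C8a) to give aryl silyl ether 23, which dilute acid cleaves to the chelated phenol 24. No stereocentre survives from this step, because C4a, C5 and C8a all become sp2, so endo/exo and facial selectivity are irrelevant, and C2 and C3 stay untouched because the medium holds neither a base able to remove H3 nor an acid able to ionise C2–O1. The selectivity required is regiochemical (H on C8, free oxygen on C5) together with periselectivity for the C5=C6 bond over the C=C–C=O heterodiene, and it rests on the matched polarisation of diene and bromo enone, with bromine lowering the LUMO, marking the carbon that takes the acetal terminus and supplying the oxidation level for aromatisation. A Lewis acid is left out on purpose, since O-activation of the vinylogous ester would make O1 a leaving group at the 2,4,5-trialkoxybenzylic C2, and 2,6-lutidine traps HBr before it can protonate the diene.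

**Step 12**
Reactants: 24 (2R,3R)-2-[2,5-bis(benzyloxy)-4-methoxyphenyl]-5-hydroxy-3,6,7-trimethoxychroman-4-one
Product: 25 (2R,3R)-2-[2,5-bis(benzyloxy)-4-methoxyphenyl]-3,5,6,7-tetramethoxychroman-4-one
Conditions: MeI (15 equiv), Ag2O (3 equiv), CH2Cl2, rt to 40 °C, dark
Reagents that add atoms: iodomethane, CI
Why: MeI/Ag2O O-methylation is an established way to etherify hydrogen-bonded ortho-acyl phenols, and it is preferred over carbonate bases or betaine-based etherification because it needs no soluble base, so the H3 removal and C2–O1 cleavage that lead to the chalcone are not triggered and the trans-(2R,3R) array is kept.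

**Step 13**
Reactants: 25 (2R,3R)-2-[2,5-bis(benzyloxy)-4-methoxyphenyl]-3,5,6,7-tetramethoxychroman-4-one
Product: 26 (2R,3R)-2-(2,5-dihydroxy-4-methoxyphenyl)-3,5,6,7-tetramethoxychroman-4-one (CNP0150769.1)
Conditions: H2 (1 atm), 10% Pd/C, EtOAc, rt; filtration and concentration under Ar
Reagents that add atoms: none
Why: Catalytic hydrogenolysis cleaves the two aryl benzyl ethers under neutral conditions, while the endocyclic C2–O1 bond and the hindered, donor-substituted C4 ketone react far more slowly, and exclusion of air protects the freed ring B hydroquinone.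

**Compound list**

| No. | Name | SMILES | Role |
|---|---|---|---|
| 1 | 2-methoxyhydroquinone | COc1cc(O)ccc1O | starting material |
| 2 | 1,4-bis(benzyloxy)-2-methoxybenzene | COc1cc(OCc2ccccc2)ccc1OCc1ccccc1 | intermediate |
| 3 | [2,5-bis(benzyloxy)-4-methoxybenzylidene]dimethyliminium chloride | COc1cc(OCc2ccccc2)c(C=[N+](C)C)cc1OCc1ccccc1.[Cl-] | intermediate |
| 4 | 2,5-bis(benzyloxy)-4-methoxybenzaldehyde | COc1cc(OCc2ccccc2)c(C=O)cc1OCc1ccccc1 | intermediate |
| 5 | (E)-1-methoxy-3-(trimethylsilyloxy)buta-1,3-diene | CO/C=C/C(=C)O[Si](C)(C)C | starting material |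
| 6 | (1E,5S)-5-[2,5-bis(benzyloxy)-4-methoxyphenyl]-1-methoxy-5-(trimethylsilyloxy)pent-1-en-3-one | COc1cc(OCc4ccccc4)c([C@H](CC(=O)/C=C/OC)O[Si](C)(C)C)cc1OCc5ccccc5 | intermediate |
| 7 | (S)-2-[2,5-bis(benzyloxy)-4-methoxyphenyl]-2,3-dihydro-4H-pyran-4-one | COc1cc(OCc4ccccc4)c([C@H]2OC=CC(=O)C2)cc1OCc5ccccc5 | intermediate |
| 8 | lithium (S)-2-[2,5-bis(benzyloxy)-4-methoxyphenyl]-2H-pyran-4-olate | COc1cc(OCc4ccccc4)c([C@H]2OC=CC([O-])=C2)cc1OCc5ccccc5.[Li+] | intermediate |
| 9 | (S)-2-[2,5-bis(benzyloxy)-4-methoxyphenyl]-4-(trimethylsilyloxy)-2H-pyran | COc1cc(OCc4ccccc4)c([C@H]2OC=CC(O[Si](C)(C)C)=C2)cc1OCc5ccccc5 | intermediate |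
| 10 | (2R,3R)-2-[2,5-bis(benzyloxy)-4-methoxyphenyl]-3-(trimethylsilyloxy)-2,3-dihydro-4H-pyran-4-one | COc1cc(OCc4ccccc4)c([C@H]2OC=CC(=O)[C@@H]2O[Si](C)(C)C)cc1OCc5ccccc5 | intermediate |
| 11 | (2R,3R)-2-[2,5-bis(benzyloxy)-4-methoxyphenyl]-3-hydroxy-2,3-dihydro-4H-pyran-4-one | COc1cc(OCc4ccccc4)c([C@H]2OC=CC(=O)[C@@H]2O)cc1OCc5ccccc5 | intermediate |
| 12 | (2R,3R)-2-[2,5-bis(benzyloxy)-4-methoxyphenyl]-3-methoxy-2,3-dihydro-4H-pyran-4-one | COc1cc(OCc4ccccc4)c([C@H]2OC=CC(=O)[C@@H]2OC)cc1OCc5ccccc5 | intermediate |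
| 13 | (2R,3R)-2-[2,5-bis(benzyloxy)-4-methoxyphenyl]-5-bromo-3-methoxy-2,3-dihydro-4H-pyran-4-one | COc1cc(OCc4ccccc4)c([C@H]2OC=C(Br)C(=O)[C@@H]2OC)cc1OCc5ccccc5 | intermediate |
| 14 | methyl methoxyacetate | COCC(=O)OC | starting material |
| 15 | lithium 1,2-dimethoxyethen-1-olate | COC=C([O-])OC.[Li+] | intermediate |
| 16 | lithium 3,4-dimethoxy-2-[methoxy(methyl)amino]-4-oxobutan-2-olate | COC(=O)C(OC)C(C)([O-])N(C)OC.[Li+] | intermediate |
| 17 | methyl 2-methoxy-3-oxobutanoate (racemic, labile centre) | COC(=O)C(OC)C(C)=O | intermediate |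
| 18 | methyl 2,3,3-trimethoxybutanoate | COC(=O)C(OC)C(C)(OC)OC | intermediate |
| 19 | methyl 2,3-dimethoxybut-2-enoate (E/Z mixture) | COC(=O)C(OC)=C(C)OC | intermediate |
| 20 | lithium 1,2,3-trimethoxybuta-1,3-dien-1-olate | C=C(OC)C(OC)=C([O-])OC.[Li+] | intermediate |
| 21 | 1,2,3-trimethoxy-1-(trimethylsilyloxy)buta-1,3-diene | C=C(OC)C(OC)=C(OC)O[Si](C)(C)C | intermediate |
| 22 | (2R,3R)-2-[2,5-bis(benzyloxy)-4-methoxyphenyl]-4a-bromo-3,5,6,7-tetramethoxy-5-(trimethylsilyloxy)-2,3,4a,5,8,8a-hexahydro-4H-chromen-4-one (cis-fused; C4a, C5, C8a transient and unassigned) | COc1cc(OCc4ccccc4)c([C@H]2OC3CC(OC)=C(OC)C(OC)(O[Si](C)(C)C)C3(Br)C(=O)[C@@H]2OC)cc1OCc5ccccc5 | intermediate |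
| 23 | (2R,3R)-2-[2,5-bis(benzyloxy)-4-methoxyphenyl]-3,6,7-trimethoxy-5-(trimethylsilyloxy)chroman-4-one | COc1cc(OCc4ccccc4)c([C@H]2Oc3cc(OC)c(OC)c(O[Si](C)(C)C)c3C(=O)[C@@H]2OC)cc1OCc5ccccc5 | intermediate |
| 24 | (2R,3R)-2-[2,5-bis(benzyloxy)-4-methoxyphenyl]-5-hydroxy-3,6,7-trimethoxychroman-4-one | COc1cc(OCc4ccccc4)c([C@H]2Oc3cc(OC)c(OC)c(O)c3C(=O)[C@@H]2OC)cc1OCc5ccccc5 | intermediate |
| 25 | (2R,3R)-2-[2,5-bis(benzyloxy)-4-methoxyphenyl]-3,5,6,7-tetramethoxychroman-4-one | COc1cc(OCc4ccccc4)c([C@H]2Oc3cc(OC)c(OC)c(OC)c3C(=O)[C@@H]2OC)cc1OCc5ccccc5 | intermediate |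
| 26 | (2R,3R)-2-(2,5-dihydroxy-4-methoxyphenyl)-3,5,6,7-tetramethoxychroman-4-one | COc1cc(O)c([C@H]2Oc3cc(OC)c(OC)c(OC)c3C(=O)[C@@H]2OC)cc1O | target |

**Step count**
Total steps: 13. Longest linear sequence: 10 (steps 1–7 and 11–13). The diene branch (steps 8–10) joins at step 11.

**Steps most likely to fail**

1. Step 11.
 - What may go wrong:
  - Cycloaddition to the push–pull alkene may be too slow, so that the diene is lost by thermal or protic decay first.
  - A stepwise first bond at C6 may be followed by β-elimination of O1 and opening of ring C.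
  - Inverse-demand addition across the enone oxygen may compete.
  - Loss of silanol in place of methanol during aromatisation would be harmless, since it leads straight to 25.
 - The fallback uses known chemistry and buys ring A instead of building it. It sets out from 4 and returns at 25.
  - Commercial 1-(6-hydroxy-2,3,4-trimethoxyphenyl)ethanone is protected (MOMCl, iPr2NEt, CH2Cl2) as 1-[6-(methoxymethoxy)-2,3,4-trimethoxyphenyl]ethanone F1.
  - Claisen–Schmidt condensation of F1 with 4 (KOH, EtOH) gives (E)-3-[2,5-bis(benzyloxy)-4-methoxyphenyl]-1-[6-(methoxymethoxy)-2,3,4-trimethoxyphenyl]prop-2-en-1-one F2.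
  - Juliá–Colonna epoxidation (poly-L-leucine, urea–H2O2, DBU, THF) gives {(2R,3S)-3-[2,5-bis(benzyloxy)-4-methoxyphenyl]oxiran-2-yl}[6-(methoxymethoxy)-2,3,4-trimethoxyphenyl]methanone F3.
  - Dilute HCl in MeOH removes the acetal. The freed {(2R,3S)-3-[2,5-bis(benzyloxy)-4-methoxyphenyl]oxiran-2-yl}(6-hydroxy-2,3,4-trimethoxyphenyl)methanone F4 closes ring C by phenol attack at the benzylic epoxide carbon, with C3 keeping its configuration. This gives trans (2R,3R)-2-[2,5-bis(benzyloxy)-4-methoxyphenyl]-3-hydroxy-5,6,7-trimethoxychroman-4-one F5.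
  - MeI/Ag2O then gives 25.

2. Step 3.
 - What may go wrong:
  - The trialkoxybenzaldehyde is a weak electrophile.
  - Chelation of the ortho benzyloxy oxygen to titanium may erode facial selectivity.
  - Ionisation at the very electron-rich benzylic carbon during the acid-induced closure may cause loss of enantiopurity.
 - The fallback sets out from 4 and returns at 7. It changes the diene, the mode of activation and the unmasking.
  - Commercial (E)-3-(tert-butyldimethylsilyloxy)-N,N-dimethylbuta-1,3-dien-1-amine, a far more reactive diene, is combined with 4. The catalyst is the hydrogen-bond donor α,α,α',α'-tetra(1-naphthyl)-2,2-dimethyl-1,3-dioxolane-4,5-dimethanol, with the antipode chosen for the S product (toluene, −40 °C).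
  - This gives (6S)-6-[2,5-bis(benzyloxy)-4-methoxyphenyl]-4-(tert-butyldimethylsilyloxy)-N,N-dimethyl-5,6-dihydro-2H-pyran-2-amine F6.
  - Acetyl chloride at −78 °C converts F6 into 7 without any Brønsted acid.

3. Step 7.
 - What may go wrong: electrophilic substitution on ring B (C3' or C6') may compete, or over-bromination may occur.
 - The fallback sets out from 12 and returns at 13.
  - Dimethylamine (THF, 0 °C to rt) opens the vinylogous ester by addition–elimination at C6. This gives (1E,4R,5R)-5-[2,5-bis(benzyloxy)-4-methoxyphenyl]-1-(dimethylamino)-5-hydroxy-4-methoxypent-1-en-3-one F7.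
  - The α carbon of F7 is far more nucleophilic than any ring B position, so NBS (1 equiv, CH2Cl2, −78 °C) gives (4R,5R)-5-[2,5-bis(benzyloxy)-4-methoxyphenyl]-2-bromo-1-(dimethylamino)-5-hydroxy-4-methoxypent-1-en-3-one F8.
  - PPTS or silica gel re-closes the ring by attack of the C5 hydroxyl at C1 with loss of the amine. This halogenation–cyclisation is known from the preparation of 3-halochromones from 2-hydroxyaryl enaminones.

**Further compounds**
F1 | step 11 | 1-[6-(methoxymethoxy)-2,3,4-trimethoxyphenyl]ethanone | CC(=O)c1c(OCOC)cc(OC)c(OC)c1OC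
F2 | step 11 | (E)-3-[2,5-bis(benzyloxy)-4-methoxyphenyl]-1-[6-(methoxymethoxy)-2,3,4-trimethoxyphenyl]prop-2-en-1-one | COCOc1cc(OC)c(OC)c(OC)c1C(=O)/C=C/c1cc(OCc2ccccc2)c(OC)cc1OCc1ccccc1
F3 | step 11 | {(2R,3S)-3-[2,5-bis(benzyloxy)-4-methoxyphenyl]oxiran-2-yl}[6-(methoxymethoxy)-2,3,4-trimethoxyphenyl]methanone | COCOc1cc(OC)c(OC)c(OC)c1C(=O)[C@@H]1O[C@H]1c1cc(OCc2ccccc2)c(OC)cc1OCc1ccccc1
F4 | step 11 | {(2R,3S)-3-[2,5-bis(benzyloxy)-4-methoxyphenyl]oxiran-2-yl}(6-hydroxy-2,3,4-trimethoxyphenyl)methanone | Oc1cc(OC)c(OC)c(OC)c1C(=O)[C@@H]1O[C@H]1c1cc(OCc2ccccc2)c(OC)cc1OCc1ccccc1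
F5 | step 11 | (2R,3R)-2-[2,5-bis(benzyloxy)-4-methoxyphenyl]-3-hydroxy-5,6,7-trimethoxychroman-4-one | COc1cc(OCc4ccccc4)c([C@H]2Oc3cc(OC)c(OC)c(OC)c3C(=O)[C@@H]2O)cc1OCc5ccccc5
F6 | step 3 | (6S)-6-[2,5-bis(benzyloxy)-4-methoxyphenyl]-4-(tert-butyldimethylsilyloxy)-N,N-dimethyl-5,6-dihydro-2H-pyran-2-amine | COc1cc(OCc4ccccc4)c([C@H]2OC(N(C)C)C=C(O[Si](C)(C)C(C)(C)C)C2)cc1OCc5ccccc5
F7 | step 7 | (1E,4R,5R)-5-[2,5-bis(benzyloxy)-4-methoxyphenyl]-1-(dimethylamino)-5-hydroxy-4-methoxypent-1-en-3-one | COc1cc(OCc4ccccc4)c([C@@H](O)[C@@H](OC)C(=O)/C=C/N(C)C)cc1OCc5ccccc5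
F8 | step 7 | (4R,5R)-5-[2,5-bis(benzyloxy)-4-methoxyphenyl]-2-bromo-1-(dimethylamino)-5-hydroxy-4-methoxypent-1-en-3-one | COc1cc(OCc4ccccc4)c([C@@H](O)[C@@H](OC)C(=O)C(Br)=CN(C)C)cc1OCc5ccccc5
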